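| flask | Z | G | remark | time |
|---|---|---|---|---|
| ash | 0.40 M | 1.1 M (fed, over 30 s) | run made earlier; the fed solution adds 0.10 times the starting volume |  |
| larch | 0.40 M | 1.8 M (fed, over 30 s) | run made earlier; the fed solution adds 0.10 times the starting volume |  |
| oak | 0.60 M | 0.80 M (fed, over 30 s) | run made earlier; the fed solution adds 0.10 times the starting volume |  |
| flask | 0.40 M | 0.800 M (fed, over 30 s) | the fed solution adds 0.10 times the starting volume | 4.0 min |

| run | time / min | J / % | L / % | Z / % |
|---|---|---|---|---|
| ash | 0.167 | 14 | 3 | 16 |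
| ash | 0.500 | 3 | 47 | 3 |
| ash | 0.833 | 6 | 65 | 2 |
| ash | 1.33 | 1 | 75 | 1 |
| ash | 2.00 | 1 | 81 | 0 |
| ash | 2.50 | 5 | 83 | 2 |
| ash | 3.00 | 0 | 79 | 4 |
| larch | 0.250 | 7 | 29 | 4 |
| larch | 0.417 | 2 | 56 | 5 |
| larch | 0.667 | 0 | 74 | 0 |
| larch | 0.833 | 3 | 78 | 3 |
| larch | 1.33 | 0 | 81 | 0 |
| larch | 2.00 | 2 | 83 | 2 |
| larch | 3.00 | 0 | 84 | 0 |
| oak | 0.667 | 5 | 31 | 4 |
| oak | 1.33 | 5 | 39 | 9 |
| oak | 2.00 | 3 | 40 | 8 |
| oak | 2.50 | 7 | 38 | 5 |
| oak | 3.00 | 7 | 39 | 10 |

(each reading ± 2 percentage points)
- percentages count the Z that a species holds: one E counts as two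
- L is meant together with its X
- every charge counts on the volume at the start, and the solution that is fed holds the whole dose
- solid, in amounts per volume of the solution: X
- steps under discussion: Z + G -> J; Z <-> D; X <-> L; G + Q -> L; 2 Z -> E; G + J -> Q
- equivalents of G to Z, everything else as given, that leave most J at 4.0 min
- the amount of J then, in percent of the Z charged
- the amount of J with the amounts as given

1. We ask first whether slowness makes the time a number to know well. But in oak, where G falls short, L reads 40% at 2.00 min and 39% at 3.00 min, a change smaller than the scatter of 2 percentage points. So we set the time aside.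

2. Each L holds 3 G, and the flask is charged 2.00 equivalents, so G is the limiting reagent. As with an unbalanced step-growth charge, we watch the shortfall: 3 minus the equivalents charged. It counts on the starting volume, so the feed volume drops out of the shortfall.

3. We join two ends. Larch, charged 4.50 equivalents, has no shortfall, and J reads 0% at 3.00 min. Oak has a shortfall of 1.67 equivalents, and its last readings average 5.67% J. The straight line between them gives the J yield per equivalent of shortfall, 3.40%. Oak also starts with more Z than the flask, 0.60 M against 0.40 M, and the line passes over that difference.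

4. An error of 0.5 equivalent in the charges moves our J by 1.7 points. The scatter of oak's averaged J moves it by 0.69 points. The charges move it further, so they are the numbers we want to know well.

5. The flask's shortfall is 1.00 equivalent, so we expect 3.40% J. The line has no peak, so it gives no best dose.

The forecast, on different grounds (“J therefore follows free Z”), gives 3% J, and 9% at 0.9 equiv.

The flask gives 3.12% J, against our 3.40%. The best dose is 0.495 equiv, with 11.6% J.

Z + G → J (k = 0.750 M⁻¹ s⁻¹); Z ⇌ D (K = 2.20, k = 0.120 s⁻¹); X ⇌ L, rate k3*(cs3 - [L]) while solid is left; crystals form when [L] > cs3 (solubility = 5.80 mM, k = 1.20 s⁻¹); G + Q → L (k = 1.10 M⁻¹ s⁻¹); 2 Z → E (k = 0.0850 M⁻¹ s⁻¹); G + J → Q (k = 0.850 M⁻¹ s⁻¹) The neighbour, charged 0.32 M of G or 0.800 equiv, has a shortfall of 2.20 equivalents, so the same yield of 3.40% per equivalent predicts 7.48% J. It ends with 10.6% J, 3.1 points above the line.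

The runs are simulated for an exercise, noise included.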